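**Conventions.** The chain is numbered C1–C16 from the CH2OH of the arm on the ether CH to the CH2OH of the other arm, so the ring carbons are C6–C11. The lactone carbonyl carbon is called C17. Compound numbers 1–37 are fixed by the steps below and used throughout.

## Analysis of the target

The core is a 6,8-dioxabicyclo[3.2.2]nonan-7-one: an oxepane (ring O, C6–C11) whose carbons C7 and C11 are spanned by a carboxylate bridge (C17(=O)–O), which also closes a 1,4-dioxan-2-one. There are four stereocentres, 6S, 7R, 10S and 11R. C7 and C11 are fully substituted, oxygen-bearing bridgeheads, and the bridge forces the C7 oxygen and the C11 carboxyl onto one face of the oxepane. The C10 hydroxyl lies on that same face, and at C6 the hydrogen points to the lactone bridge while the C1–C5 arm points to the C8–C10 bridge. Both arms end in (Z)-trisubstituted allylic alcohols (C2=C3 and C14=C15, CH2OH cis to the chain), whose geometry must be made stereospecifically. Sensitive elements are the allylic alcohols (acid, oxidants, hydrogenation) and the bridged lactone, which with the free C10 hydroxyl is a β-hydroxy ester open to base. The hard parts are the quaternary C11 (ring oxygen, carboxyl, chain, carbinol neighbour), the tertiary ester oxygen at C7, and the need to finish all ring oxidation before the oxidisable arms arrive. The strategy rests on the fact that C6–C11, with the methyl on C7 and the oxygen on C10, are the ring of (S)-carvone (carbonyl carbon = C6, methyl-bearing carbon = C7, stereocentre = C10, α′-methylene = C11), and that the ring oxygen sits between C6 and C11, where oxygen insertion beside the ketone would put it.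

## Retrosynthetic reasoning

**C13–C14 and the protecting groups.** Target 37 is the desilylated form of 36. In 36 the sp3–sp2 bond C13–C14 is cut, giving bromide 30 and alkenyl iodide 34. Cutting beside the alkene rather than through it means the Z geometry is made in a small fragment (34, from 31 by way of 33) and transferred with retention. An olefination on the core would need an ester reduction next to the lactone. The forward coupling must tolerate the lactone, which an alkylzinc does.

**C5–C6 and the C6 hydrogen.** Oxepane 30 comes from lactol 29, and 29 from dilactone bromide 19 plus Grignard reagent 28 (made from 27). The cut is made here because C6 is the carbon that the ring expansion delivers as a carbonyl. The arm enters as a nucleophile and the hydrogen afterwards, inside the rigid bicycle. The forward steps must add once, at C6 and not at C17, and deliver hydride from the lactone-bridge face.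

**The C13 handle.** Bromide 19 comes from silyl ether 18 by direct exchange. A free C13 hydroxyl would sit γ to C17 and could translactonise, so it is never liberated.

**O–C7.** Dilactone 18 is opened at the C7–O bond to acid 16 (through ketene acetal 17). C7 is the α-carbon of the ring lactone, so it can be made nucleophilic and then oxidised, and the C11 carboxyl can reach it from one face only. This sets C7 without reagent control and makes the C7 epimer mixture of 16 irrelevant.

**Oxidation level of C17.** Acid 16 goes back through alcohol 15 to benzyl ether 14. The benzyl ether survives the peracid, and its hydrogenolysis is placed before any alkene is present.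

**O–C11 (key disconnection).** Lactone 14 is the oxygen-insertion product of cyclohexanone 13. One skeletal C–C bond (C6–C11) becomes C–O with retention at C11, which turns the carvone ring into the oxepane and leaves C6 as a carbonyl for the two operations above.

**Adjusting 13.** Ketone 13 comes from enone 12 by conjugate reduction, 12 from diol 11 by silylation, 11 from triol 10 by allylic oxidation, and 10 from ester acetate 9 by global hydride reduction. Reducing everything and reoxidising only the allylic alcohol solves the problem of reducing an ester beside a ketone.

**C10–O.** Acetate 9 comes from isopropenyl compound 7 (through hydroperoxide 8) by ozonolysis and carbon-to-oxygen rearrangement with retention, so the carvone stereocentre becomes the C10 carbinol.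

**C11–C12 and C11–C17.** Enone 7 comes from 4 and bromo ester 5, and 4 from carvone 1 and chloromethyl ether 2. Each electrophile enters anti to the isopropenyl group, so the order (one-carbon unit first, two-carbon unit second) fixes C11.

**Arm pieces.** Bromide 27 goes back through 26, 25, 24 and 23 to ynoate 22 and alkyne 20 (by way of 21). Iodide 34 goes back through 33 to propargyl alcohol 31 (by way of 32). Both Z alkenes come from stereospecific additions to alkynes.

## Alternatives that were turned down

**Alternative 1:** The disconnection is C10–C11, with the ester bond O–C8 as the bond that is given up. The precursor is the seven-membered 1,4-dioxepan-2-one A1, in which C17 is esterified to a C8 carbinol carrying an (E)-2-(pinacolboryl)vinyl group. Enolisation and O-silylation (LiN(SiMe3)2, Me3SiCl) would set off a [3,3] shift through the boat arrangement that the ring enforces, giving oxepene acid A2 with a cis C8=C9 bond, the C10 boronate and the quaternary C11.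
- For: C10 and C11 are made together with their relationship fixed by alkene geometry and a forced transition-state shape. C6, C7 and both arms are already in place, so there is no late choice between two ester carbonyls and no late reduction at C6. On convergence and on C6 it is stronger than the chosen route.
- Against: A1 needs the contiguous C6/C7/C8 triad, including the tertiary ether at C7, from acyclic stereocontrol, plus a stereodefined alkenyl boronate. After the rearrangement the ring alkene must be saturated beside two trisubstituted alkenes, the C–B bond oxidised and the lactone closed.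
- Comparison: assembling A1 would take at least as many steps as the whole carvone sequence. The chosen route instead buys the ring with C10 in place, sets C11 by alkylation of a cyclic enolate, and confines the strategic risk to one oxidation.

**Alternative 2:** The disconnections are O–C11 and C10–C11 at once. The precursor is the acyclic diazo ester A3 (C11 as the diazo carbon, ester of the C7 tertiary alcohol, free C6 hydroxyl, C10 aldehyde). With Rh2(O2CC(CH3)3)4, loss of nitrogen gives a metal carbenoid at C11, the C6 hydroxyl attacks it, and the resulting ylide/enol adds to the C10 aldehyde, closing the dioxanone and the oxepane to give A4, the bis-silyl ether of the target.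
- For: unmatched step economy. Both rings, two bonds and two stereocentres form in one step, one deprotection from the target. On step count it is clearly stronger.
- Against: the carbenoid carbon carries a CH2 group, so 1,2-hydride shift to an enoate is a fast leak. Simple O–H insertion by proton transfer competes with the aldol trap. The aldol must close a seven-membered ring and set C10 and C11 with no evident control element. The trisubstituted alkenes are potential cyclopropanation sites. All material is staked on the last C–C bond-forming step.
- Comparison: the chosen route gives up brevity for stereocentres set one at a time by elements that can be checked (C10 from the terpene, C11 from ring alkylation, C7 by a tether).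

**Alternative 3:** The disconnections are O–C11 and C11–C17. The precursor is the acyclic ketone A5 with a free C6 hydroxyl. In a Jocic-type sequence, chloroform-derived trichloromethanide (CHCl3, LiN(SiMe3)2) attacks the C11 carbonyl. After DBU-induced loss of chloride, the C6 oxygen displaces the former carbonyl oxygen at C11 with inversion, and the CCl3 carbon ends as the carboxyl group of acid A6.
- For: the α-alkoxy acid is made directly, the carboxyl carbon comes from chloroform, and the inversion is stereospecific. It never passes through a dilactone with two similar carbonyls, and on that point it is stronger.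
- Against: the C11 configuration is decided by the facial selectivity of addition to an open-chain α-silyloxy ketone. The ring closure is a seven-membered etherification at a fully substituted carbon in competition with external nucleophiles. A6 carries only stubs of both arms, so two separate Z-olefin constructions and the C7 lactonisation remain.
- Comparison: it matches the chosen route in forming O–C11 with defined configuration, but the chosen route takes C11 from a cyclic enolate alkylation and C10 from the starting material, and is shorter after the ring is formed.

Key step: step 8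

## Route

Remark on the chemistry (assumption): C7 of 13–16 is formed as an epimer mixture that converges at 17 (one epimer is drawn), and the carbinol carbon C6 of 10, the peroxyketal carbon of 8 and the hemiketal carbon of 29 are mixtures and are written without descriptor.

Step 1
Reactants: 1 (S)-carvone; 2 benzyl chloromethyl ether
Product: 4 trans-6-(benzyloxymethyl)carvone, via lithium dienolate 3 (not isolated)
Conditions: LiN(iPr)2, THF, −78 °C; then 2, −78 to −20 °C
Reagents that add atoms: none
Why: Kinetic deprotonation at the α′-methylene gives the cross-conjugated lithium dienolate, which is C-alkylated by the reactive chloromethyl ether (enolate alkylation); the electrophile enters anti to the isopropenyl group, and this centre is flattened again in step 2.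

Step 2
Reactants: 4 trans-6-(benzyloxymethyl)carvone; 5 tert-butyl bromoacetate
Product: 7 quaternary enone ester, via lithium enolate 6 (not isolated)
Conditions: LiN(iPr)2, THF, −78 °C; then 5, DMPU, −78 to −30 °C
Reagents that add atoms: none
Why: The last α′-hydrogen is removed and the tetrasubstituted enolate is alkylated on the face opposite the neighbouring isopropenyl group (enolate alkylation of a 6-substituted carvone), which puts CH2CO2tBu trans and CH2OBn cis to isopropenyl and so sets C11; the reactive α-bromo ester should capture the enolate at low temperature before it can lose benzyloxide.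

Step 3
Reactants: 7 quaternary enone ester
Product: 9 enone acetate, via methoxy hydroperoxide 8 (not isolated)
Conditions: O3, CH2Cl2/MeOH, −78 °C (indicator end point); then Ac2O, Et3N, DMAP, CH2Cl2, 0 °C to rt
Reagents that add atoms: ozone (O=[O+][O-]); methanol (CO)
Why: The electron-rich 1,1-disubstituted alkene is ozonised in preference to the enone and the carbonyl oxide is trapped by methanol; acetylation of the hydroperoxide starts the Criegee rearrangement, in which C10 shifts from carbon to oxygen with retention, and demethylation of the dialkoxycarbenium ion leaves the C10 acetate.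

Step 4
Reactants: 9 enone acetate
Product: 10 enetriol
Conditions: LiAlH4, Et2O, −78 to 0 °C
Reagents that add atoms: none
Why: Hydride reduces the tert-butyl ester to the primary alcohol, cleaves the acetate and reduces the enone carbonyl in the 1,2-sense (ester and ketone reduction); the new allylic carbinol centre is removed again in step 5.

Step 5
Reactants: 10 enetriol
Product: 11 enone diol
Conditions: MnO2, CH2Cl2, rt
Reagents that add atoms: none
Why: Activated MnO2 oxidises only the allylic alcohol (chemoselective allylic oxidation), so the C6 ketone returns while the primary and the saturated secondary hydroxyl stay free.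

Step 6
Reactants: 11 enone diol
Product: 12 bis-TBS enone
Conditions: t-BuMe2SiOSO2CF3, 2,6-lutidine, CH2Cl2, −78 to 0 °C
Reagents that add atoms: tert-butyldimethylsilyl trifluoromethanesulfonate (CC(C)(C)[Si](C)(C)OS(=O)(=O)C(F)(F)F)
Why: The silyl triflate silylates the primary and the hindered secondary hydroxyl alike (silyl ether formation), and the weak base avoids retro-aldol cleavage of the β-hydroxy ketone.

Step 7
Reactants: 12 bis-TBS enone
Product: 13 cyclohexanone (key-step precursor)
Conditions: LiBH(s-Bu)3, THF, −78 °C; aq. NH4Cl
Reagents that add atoms: none
Why: The bulky borohydride adds 1,4 to the β-unsubstituted enone because the carbonyl is screened by the adjacent quaternary carbon (conjugate reduction); protonation of the enolate gives both C7 epimers, which are carried on together.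

Step 8
Reactants: 13 cyclohexanone (key-step precursor)
Product: 14 oxepan-2-one (key-step product)
Conditions: (CF3CO)2O, urea·H2O2, Na2HPO4, CH2Cl2, 0 °C to rt
Reagents that add atoms: trifluoroperacetic acid, made in the flask (OOC(=O)C(F)(F)F)
Why: Baeyer–Villiger oxidation: the peracid adds to the C6 carbonyl to give the tetrahedral peroxy adduct, and the α-carbon whose bond lies antiperiplanar to the O–O bond and best carries positive charge shifts from C6 to oxygen as trifluoroacetate leaves. The closest known reaction type is the Baeyer–Villiger oxidation of α,α-disubstituted cyclohexanones with buffered CF3CO3H, in which the fully substituted carbon migrates with retention. The seven-membered lactone is not closed by a cyclisation but arises by ring expansion, oxygen being inserted into the C6–C11 bond of the six-membered ring. No stereocentre is created; C11 keeps its configuration because the migrating carbon shifts suprafacially and is never free, and C10 is a spectator. The step needs migration of quaternary C11 in preference to secondary C7: full substitution of C11 favours it, while the two β-oxygens (CH2OBn and the C10 silyl ether) withdraw electron density and slow the shift. For that reason the most reactive practical peracid with the best leaving group is used, and Na2HPO4 keeps the medium from cleaving the silyl ethers or opening the lactone. Both C7 epimers of 13 give lactones that converge in step 11.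

Step 9
Reactants: 14 oxepan-2-one (key-step product)
Product: 15 hydroxymethyl lactone
Conditions: H2 (1 atm), Pd/C, EtOAc, rt
Reagents that add atoms: none
Why: Hydrogenolysis of the benzyl ether; the silyl ethers and the lactone are inert and no alkene is present yet.

Step 10
Reactants: 15 hydroxymethyl lactone
Product: 16 lactone acid
Conditions: TEMPO (cat.), NaOCl (cat.), NaClO2, MeCN/phosphate buffer pH 6.7, 35 °C
Reagents that add atoms: sodium chlorite ([Na+].[O-]Cl=O)
Why: Oxoammonium oxidation to the aldehyde and chlorite oxidation in the same pot give the acid near neutral pH (TEMPO/chlorite oxidation); the aldehyde has no α-hydrogen, so C11 cannot epimerise, and the silyl ethers survive.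

Step 11
Reactants: 16 lactone acid
Product: 18 bridged dilactone, via silyl ketene acetal 17 (not isolated)
Conditions: LiN(iPr)2 (2.2 equiv), Me3SiCl, THF, −78 °C; then PhI(OAc)2, CH2Cl2, −78 to 0 °C
Reagents that add atoms: none
Why: Proposed new method: the ketene acetal carbon C7 attacks the trivalent iodine of PhI(OAc)2 and becomes electrophilic, and the silyl ester on C11, which can reach C7 on its own face only, displaces iodobenzene and closes the six-membered 1,4-dioxane-2,5-dione ring, so the C7 oxygen is set cis to the C11 carboxyl whatever the C7 configuration of 16; the closest known reactions are the α-acyloxylation and α-sulfonyloxylation of ketene silyl acetals and the oxidative lactonisation of keto acids with hypervalent iodine reagents.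

Step 12
Reactants: 18 bridged dilactone
Product: 19 dilactone bromide
Conditions: Ph3PBr2, CH2Cl2, 0 °C to rt
Reagents that add atoms: triphenylphosphine dibromide (BrP(Br)(c1ccccc1)(c1ccccc1)c1ccccc1)
Why: The primary silyl ether is converted directly into the bromide (oxyphosphonium formation with loss of the silyl bromide, then SN2 by bromide), so a free C13 hydroxyl that could translactonise onto C17 never appears; the hindered secondary silyl ether at C10 should not react.

Step 13
Reactants: 20 tert-butyl(but-3-yn-1-yloxy)dimethylsilane
Product: 22 methyl ynoate, via lithium acetylide 21 (not isolated)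
Conditions: n-BuLi, THF, −78 °C; then ClCO2Me, −78 to 0 °C
Reagents that add atoms: methyl chloroformate (COC(Cl)=O)
Why: Deprotonation of the terminal alkyne and C-acylation of the acetylide with the chloroformate.

Step 14
Reactants: 22 methyl ynoate
Product: 23 (Z)-enoate
Conditions: MeLi, CuI, THF, −78 °C (Me2CuLi); then 22, −78 °C; MeOH, then aq. NH4Cl at −78 °C
Reagents that add atoms: lithium dimethylcuprate, from MeLi and CuI ([Li+].C[Cu-]C)
Why: syn-Carbocupration of the ynoate and cold protonation with retention put the new methyl group cis to hydrogen, i.e. the CH2CH2O chain cis to the ester (Z); keeping the alkenylcopper species at −78 °C prevents leakage through the allenoate.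

Step 15
Reactants: 23 (Z)-enoate
Product: 24 (Z)-allylic alcohol
Conditions: i-Bu2AlH, CH2Cl2, −78 °C
Reagents that add atoms: none
Why: 1,2-Reduction of the conjugated ester to the allylic alcohol (hydride reduction) without change of alkene geometry.

Step 16
Reactants: 24 (Z)-allylic alcohol
Product: 25 bis-silyl ether
Conditions: t-BuPh2SiCl, imidazole, CH2Cl2, rt
Reagents that add atoms: tert-butyl(chloro)diphenylsilane (CC(C)(C)[Si](Cl)(c1ccccc1)c1ccccc1)
Why: Silylation of the allylic alcohol; the diphenylsilyl group is chosen because it outlasts the acidic removal of the primary TBS group and the Lewis acid of step 20.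

Step 17
Reactants: 25 bis-silyl ether
Product: 26 homoallylic alcohol
Conditions: PPTS, MeOH, rt
Reagents that add atoms: none
Why: Acid-catalysed methanolysis removes the primary TBS ether much faster than the tert-butyldiphenylsilyl ether (selective desilylation).

Step 18
Reactants: 26 homoallylic alcohol
Product: 27 homoallylic bromide
Conditions: CBr4, PPh3, CH2Cl2, 0 °C
Reagents that add atoms: carbon tetrabromide (BrC(Br)(Br)Br)
Why: Appel bromination, an SN2 reaction at a primary carbon under neutral conditions that leaves the alkene geometry untouched.

Step 19
Reactants: 27 homoallylic bromide; 19 dilactone bromide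
Product: 29 bicyclic lactol, via Grignard reagent 28 (not isolated)
Conditions: Mg, THF, rt; then 19, THF, −78 °C; aq. NH4Cl at −78 °C
Reagents that add atoms: none
Why: Grignard addition to a lactone carbonyl stopped at the hemiketal, because the magnesium hemiketal alkoxide is held in the six-membered dioxanone ring of the bicycle and should not collapse to a ketone at −78 °C. Of the two ester carbonyls C6 should be the more accessible, since C17 is flanked by the C10 silyl ether on one face and by the C12–C13 chain on the other while C6 has only the bridgehead methyl and C8H2 nearby; neither carbonyl can enolise.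

Step 20
Reactants: 29 bicyclic lactol
Product: 30 oxepane bromide
Conditions: Et3SiH, Me3SiOSO2CF3 (cat.), CH2Cl2, −78 to −40 °C
Reagents that add atoms: none
Why: The silyl triflate ionises the hemiketal to the bicyclic oxocarbenium ion at C6, which Et3SiH reduces (ionic reduction of a lactol); hydride is expected to enter from the face of the flat, hydrogen-free lactone bridge rather than from the face of the C8–C10 methylene bridge, which puts H on the lactone side and the arm toward C8, the S configuration at C6.

Step 21
Reactants: 31 propargyl alcohol
Product: 33 (Z)-iodo alcohol, via alkenylmagnesium 32 (not isolated)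
Conditions: MeMgBr, CuI (cat.), THF, −10 °C to rt; then I2, −78 to 0 °C
Reagents that add atoms: methylmagnesium bromide (C[Mg]Br); iodine ([I][I])
Why: Copper-catalysed anti-carbomagnesiation of the propargylic alkoxide puts methyl on C2 and magnesium on C3, held cis to the CH2O group in a five-membered chelate, and iodinolysis proceeds with retention to give the iodide cis to CH2OH.

Step 22
Reactants: 33 (Z)-iodo alcohol
Product: 34 (Z)-alkenyl iodide
Conditions: t-BuMe2SiCl, imidazole, CH2Cl2, rt
Reagents that add atoms: tert-butyl(chloro)dimethylsilane (CC(C)(C)[Si](C)(C)Cl)
Why: Silyl ether formation, so that the alcohol does not protonate the alkylzinc in step 23.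

Step 23
Reactants: 30 oxepane bromide; 34 (Z)-alkenyl iodide
Product: 36 tris-silyl ether, via alkylzinc bromide 35 (not isolated)
Conditions: Zn, I2 (cat.), DMA, 70 °C; then 34, Pd(PPh3)4 (cat.), rt to 40 °C
Reagents that add atoms: none
Why: Zinc insertion into the primary bromide gives an alkylzinc that tolerates the lactone, and Negishi coupling with the alkenyl iodide at zerovalent palladium proceeds with retention of alkene geometry, forming C13–C14 with the CH2O group cis to the chain.

Step 24
Reactants: 36 tris-silyl ether
Product: 37 target
Conditions: HF·pyridine, pyridine, THF, 0 °C to rt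
Reagents that add atoms: none
Why: Fluoride cleaves all three silyl ethers under mildly acidic conditions (global desilylation); basic fluoride sources are avoided because of the lactone and the β-hydroxy ester motif at C10/C17.

## Compound list

1 | (S)-carvone | CC1=CC[C@@H](CC1=O)C(C)=C | starting material
2 | benzyl chloromethyl ether | ClCOCc1ccccc1 | starting material
3 | lithium dienolate of carvone (O–Li on C6, C6=C11) | CC1=CC[C@H](C(C)=C)C=C1O[Li] | intermediate (not isolated)
4 | trans-6-(benzyloxymethyl)carvone (CH2OBn on C11 trans to isopropenyl on C10) | CC1=CC[C@H](C(C)=C)[C@@H](COCc2ccccc2)C1=O | intermediate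
5 | tert-butyl bromoacetate | CC(C)(C)OC(=O)CBr | starting material
6 | lithium enolate of 4 (C6=C11) | CC1=CC[C@H](C(C)=C)C(COCc2ccccc2)=C1O[Li] | intermediate (not isolated)
7 | quaternary enone ester (C11: CH2OBn cis and CH2CO2tBu trans to isopropenyl) | CC1=CC[C@H](C(C)=C)[C@@](COCc2ccccc2)(CC(=O)OC(C)(C)C)C1=O | intermediate
8 | methoxy hydroperoxide (C10 bears C(CH3)(OCH3)OOH) | CC1=CC[C@H](C(C)(OC)OO)[C@@](COCc2ccccc2)(CC(=O)OC(C)(C)C)C1=O | intermediate (not isolated)
9 | enone acetate (C10 OAc, configuration retained) | CC1=CC[C@H](OC(C)=O)[C@@](COCc2ccccc2)(CC(=O)OC(C)(C)C)C1=O | intermediate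
10 | enetriol (C6 carbinol, C10 OH, C13 OH; C6 epimers) | CC1=CC[C@H](O)[C@@](COCc2ccccc2)(CCO)C1O | intermediate
11 | enone diol (C6 ketone, C10 OH, C13 OH) | CC1=CC[C@H](O)[C@@](COCc2ccccc2)(CCO)C1=O | intermediate
12 | bis-TBS enone | CC1=CC[C@H](O[Si](C)(C)C(C)(C)C)[C@@](COCc2ccccc2)(CCO[Si](C)(C)C(C)(C)C)C1=O | intermediate
13 | cyclohexanone, key-step precursor (C6 ketone; C11 with CH2OBn cis and CH2CH2OTBS trans to the C10 silyl ether; C7 epimer drawn) | CC(C)(C)[Si](C)(C)OCC[C@@]1(COCc2ccccc2)C(=O)[C@H](C)CC[C@@H]1O[Si](C)(C)C(C)(C)C | intermediate
14 | oxepan-2-one, key-step product (ring O between C6 and C11) | CC(C)(C)[Si](C)(C)OCC[C@@]1(COCc2ccccc2)OC(=O)[C@H](C)CC[C@@H]1O[Si](C)(C)C(C)(C)C | intermediate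
15 | hydroxymethyl lactone (C17 as CH2OH) | CC(C)(C)[Si](C)(C)OCC[C@@]1(CO)OC(=O)[C@H](C)CC[C@@H]1O[Si](C)(C)C(C)(C)C | intermediate
16 | lactone acid (C17 as CO2H) | CC(C)(C)[Si](C)(C)OCC[C@@]1(C(=O)O)OC(=O)[C@H](C)CC[C@@H]1O[Si](C)(C)C(C)(C)C | intermediate
17 | silyl ketene acetal (C6=C7, trimethylsilyl ester on C17) | CC(C)(C)[Si](C)(C)OCC[C@@]1(C(=O)O[Si](C)(C)C)OC(O[Si](C)(C)C)=C(C)CC[C@@H]1O[Si](C)(C)C(C)(C)C | intermediate (not isolated)
18 | bridged dilactone (C17 lactone to the C7 oxygen, C6 lactone; C10 OTBS, C13 OTBS) | CC(C)(C)[Si](C)(C)OCC[C@@]12OC(=O)[C@@](C)(CC[C@@H]1O[Si](C)(C)C(C)(C)C)OC2=O | intermediate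
19 | dilactone bromide (C13 Br) | BrCC[C@@]12OC(=O)[C@@](C)(CC[C@@H]1O[Si](C)(C)C(C)(C)C)OC2=O | intermediate
20 | tert-butyl(but-3-yn-1-yloxy)dimethylsilane | C#CCCO[Si](C)(C)C(C)(C)C | starting material
21 | lithium acetylide of 20 | [Li]C#CCCO[Si](C)(C)C(C)(C)C | intermediate (not isolated)
22 | methyl 5-(tert-butyldimethylsilyloxy)pent-2-ynoate | COC(=O)C#CCCO[Si](C)(C)C(C)(C)C | intermediate
23 | methyl (Z)-5-(tert-butyldimethylsilyloxy)-3-methylpent-2-enoate | COC(=O)/C=C(/C)CCO[Si](C)(C)C(C)(C)C | intermediate
24 | (Z)-5-(tert-butyldimethylsilyloxy)-3-methylpent-2-en-1-ol | OC/C=C(/C)CCO[Si](C)(C)C(C)(C)C | intermediate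
25 | bis-silyl ether (C1 O-tert-butyldiphenylsilyl, C5 O-TBS, Z) | CC(C)(C)[Si](C)(C)OCC/C(C)=C\CO[Si](c1ccccc1)(c1ccccc1)C(C)(C)C | intermediate
26 | (Z)-5-(tert-butyldiphenylsilyloxy)-3-methylpent-3-en-1-ol | OCC/C(C)=C\CO[Si](c1ccccc1)(c1ccccc1)C(C)(C)C | intermediate
27 | (Z)-5-bromo-3-methylpent-2-enyl tert-butyldiphenylsilyl ether | BrCC/C(C)=C\CO[Si](c1ccccc1)(c1ccccc1)C(C)(C)C | intermediate
28 | Grignard reagent from 27 | Br[Mg]CC/C(C)=C\CO[Si](c1ccccc1)(c1ccccc1)C(C)(C)C | intermediate (not isolated)
29 | bicyclic lactol (C6 hemiketal carrying the C1–C5 arm; C17 lactone) | BrCC[C@@]12OC(O)(CC/C(C)=C\CO[Si](c3ccccc3)(c3ccccc3)C(C)(C)C)[C@@](C)(CC[C@@H]1O[Si](C)(C)C(C)(C)C)OC2=O | intermediate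
30 | oxepane bromide (C6 H on the lactone side, S) | BrCC[C@@]12O[C@@H](CC/C(C)=C\CO[Si](c3ccccc3)(c3ccccc3)C(C)(C)C)[C@@](C)(CC[C@@H]1O[Si](C)(C)C(C)(C)C)OC2=O | intermediate
31 | propargyl alcohol | C#CCO | starting material
32 | alkenylmagnesium from 31 (Mg on C3 cis to CH2O) | Br[Mg]OC/C(C)=C\[Mg]Br | intermediate (not isolated)
33 | (Z)-3-iodo-2-methylprop-2-en-1-ol | OC/C(C)=C\I | intermediate
34 | (Z)-alkenyl iodide, TBS ether of 33 | CC(C)(C)[Si](C)(C)OC/C(C)=C\I | intermediate
35 | alkylzinc bromide from 30 | Br[Zn]CC[C@@]12O[C@@H](CC/C(C)=C\CO[Si](c3ccccc3)(c3ccccc3)C(C)(C)C)[C@@](C)(CC[C@@H]1O[Si](C)(C)C(C)(C)C)OC2=O | intermediate (not isolated)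
36 | tris-silyl ether of the target (C1 O-tert-butyldiphenylsilyl, C10 and C16 O-TBS) | CC(C)(C)[Si](C)(C)OC/C(C)=C\CC[C@@]12O[C@@H](CC/C(C)=C\CO[Si](c3ccccc3)(c3ccccc3)C(C)(C)C)[C@@](C)(CC[C@@H]1O[Si](C)(C)C(C)(C)C)OC2=O | intermediate
37 | target CNP0105745.1 (6S,7R,10S,11R; 2Z,14Z) | C/C(=C/CC[C@@]12O[C@@H](CC/C(C)=C\CO)[C@@](C)(CC[C@@H]1O)OC2=O)CO | target

## Step count and risk

Total: 24 steps. Longest linear sequence: 16 steps from 1 (steps 1–12, 19, 20, 23, 24). Side sequences: 6 steps from 20 to 27, and 2 steps from 31 to 34.

**Step 11 (proposed new method).** Capture of the iodine-bound intermediate by external acetate instead of the tethered carboxyl, oxidative dimerisation of the ketene acetal, or loss of the silyl groups before oxidation would all divert the reaction. The fallback uses known reactions and sets out from 14. The potassium enolate (KN(SiMe3)2, THF, −78 °C) is hydroxylated with 2-(phenylsulfonyl)-3-phenyloxaziridine to the C7-hydroxy lactone F1. Hydrogenolysis (H2, Pd/C) gives the diol F2, and TEMPO/NaClO2 oxidation gives the hydroxy acid F3. Lactonisation with 2,4,6-trichlorobenzoyl chloride, Et3N and DMAP (Yamaguchi conditions) closes only the epimer whose C7 hydroxyl faces the carboxyl and returns to 18. The price is that the C7 face is then chosen by approach of the oxidant to the enolate and no longer by the tether.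

**Step 8 (key step).** Competing migration of C7 would give the regioisomeric lactone, and a slow oxidation of the hindered ketone would expose the silyl ethers to acid for longer. The fallback sets out from 13. Enolisation (KN(SiMe3)2) and chlorination with N-chlorosuccinimide give the C7-chloro ketone F4, in which the halogen makes C7 a very poor migrating group. CF3CO3H then inserts on the C11 side to give the C7-chloro lactone F5, and Bu3SnH/AIBN removes the chlorine and returns to 14.

**Step 19.** Poor site selectivity between the two ester carbonyls (addition at C17 instead of C6) is the main danger, since the dilactone is nearly symmetric. A second addition after opening of the hemiketal is the lesser one. The fallback reorders the sequence so that the bulkier silyloxyethyl chain screens C17. It sets out from 18 (before step 12). Addition of 28 gives the lactol F6, Et3SiH with the silyl triflate gives the reduced oxepane F7, and Ph3PBr2 then converts the primary silyl ether into the bromide and returns to 30.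

**Step 20.** Hydride delivery from the C8–C10 face would give the wrong C6 configuration, and ionisation may be slow because both neighbouring carbons carry acyloxy groups, which would endanger the allylic silyl ether. The fallback reverses the order of bond formation at C6 and sets out from 19. Reduction with i-Bu2AlH at −78 °C and acetylation in the same flask (Ac2O, pyridine, DMAP) give the C6 lactol acetate F8. Transmetalation of 28 with ZnCl2 gives the dialkylzinc F9. With the silyl triflate, F9 alkylates the oxocarbenium ion that now carries hydrogen. A carbon nucleophile entering from the face that hydride preferred gives the opposite C6 configuration, so this returns to 30 if the direct reduction goes the wrong way. The reduction in this fallback faces the same C6/C17 choice as step 19.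

**Step 2.** Loss of benzyloxide from the β-benzyloxy enolate, or slow and unselective alkylation at the crowded carbon, would erode the yield and the C11 configuration. The fallback uses a faster electrophile and sets out from 4. Alkylation with allyl bromide gives 6-allyl-6-(benzyloxymethyl)carvone F10. Ozonolysis in CH2Cl2/MeOH cleaves both terminal alkenes. Treatment with Ac2O, Et3N and DMAP turns the isopropenyl-derived hydroperoxide into the acetate and the allyl-derived one into the methyl ester, giving the acetate methyl ester F11. Any aldehyde from the other mode of ozonide cleavage is reduced to the same alcohol. LiAlH4 then returns to 10.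

## Further compounds

F1 | step 11 | C7-hydroxy lactone (OH cis to CH2OBn) | CC(C)(C)[Si](C)(C)OCC[C@@]1(COCc2ccccc2)OC(=O)[C@](C)(O)CC[C@@H]1O[Si](C)(C)C(C)(C)C
F2 | step 11 | C7-hydroxy lactone diol (C17 as CH2OH) | CC(C)(C)[Si](C)(C)OCC[C@@]1(CO)OC(=O)[C@](C)(O)CC[C@@H]1O[Si](C)(C)C(C)(C)C
F3 | step 11 | C7-hydroxy lactone acid | CC(C)(C)[Si](C)(C)OCC[C@@]1(C(=O)O)OC(=O)[C@](C)(O)CC[C@@H]1O[Si](C)(C)C(C)(C)C
F4 | step 8 | C7-chloro ketone (C7 epimers) | CC(C)(C)[Si](C)(C)OCC[C@@]1(COCc2ccccc2)C(=O)C(C)(Cl)CC[C@@H]1O[Si](C)(C)C(C)(C)C
F5 | step 8 | C7-chloro oxepan-2-one | CC(C)(C)[Si](C)(C)OCC[C@@]1(COCc2ccccc2)OC(=O)C(C)(Cl)CC[C@@H]1O[Si](C)(C)C(C)(C)C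
F6 | step 19 | bicyclic lactol with C13 silyl ether | CC(C)(C)[Si](C)(C)OCC[C@@]12OC(O)(CC/C(C)=C\CO[Si](c3ccccc3)(c3ccccc3)C(C)(C)C)[C@@](C)(CC[C@@H]1O[Si](C)(C)C(C)(C)C)OC2=O
F7 | step 19 | C6-reduced oxepane with C13 silyl ether | CC(C)(C)[Si](C)(C)OCC[C@@]12O[C@@H](CC/C(C)=C\CO[Si](c3ccccc3)(c3ccccc3)C(C)(C)C)[C@@](C)(CC[C@@H]1O[Si](C)(C)C(C)(C)C)OC2=O
F8 | step 20 | C6 lactol acetate of 19 | BrCC[C@@]12OC(OC(C)=O)[C@@](C)(CC[C@@H]1O[Si](C)(C)C(C)(C)C)OC2=O
F9 | step 20 | dialkylzinc from 28 | CC(C)(C)[Si](c1ccccc1)(c1ccccc1)OC/C=C(C)\CC[Zn]CC/C(C)=C\CO[Si](c1ccccc1)(c1ccccc1)C(C)(C)C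
F10 | step 2 | 6-allyl-6-(benzyloxymethyl)carvone (allyl trans to isopropenyl) | CC1=CC[C@H](C(C)=C)[C@@](COCc2ccccc2)(CC=C)C1=O
F11 | step 2 | enone acetate methyl ester | CC1=CC[C@H](OC(C)=O)[C@@](COCc2ccccc2)(CC(=O)OC)C1=O
A1 | alternative 1 | 1,4-dioxepan-2-one with the (E)-2-(pinacolboryl)vinyl group on C8 | CC(C)(C)[Si](C)(C)OC/C(C)=C\CCC1O[C@@H](CC/C(C)=C\CO[Si](C)(C)C(C)(C)C)[C@](C)(O[Si](CC)(CC)CC)[C@H](OC1=O)/C=C/B2OC(C)(C)C(C)(C)O2
A2 | alternative 1 | oxepene-2-carboxylic acid with the C10 boronate | C/C(=C/CC[C@@]1(C(=O)O)O[C@@H](CC/C(C)=C\CO[Si](C)(C)C(C)(C)C)[C@](C)(O[Si](CC)(CC)CC)/C=C\[C@@H]1B2OC(C)(C)C(C)(C)O2)CO[Si](C)(C)C(C)(C)C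
A3 | alternative 2 | acyclic α-diazo ester of the C7 alcohol with free C6 hydroxyl and C10 aldehyde | CC(C)(C)[Si](C)(C)OC/C(C)=C\CCC(=[N+]=[N-])C(=O)O[C@](C)(CCC=O)[C@@H](O)CC/C(C)=C\CO[Si](C)(C)C(C)(C)C
A4 | alternative 2 | bis-TBS ether of the target | C/C(=C/CC[C@@]12O[C@@H](CC/C(C)=C\CO[Si](C)(C)C(C)(C)C)[C@@](C)(CC[C@@H]1O)OC2=O)CO[Si](C)(C)C(C)(C)C
A5 | alternative 3 | acyclic C11 ketone with free C6 hydroxyl | CC(C)[Si](OCCCC(=O)[C@@H](O[Si](C)(C)C(C)(C)C)CC[C@@](C)(O[Si](CC)(CC)CC)[C@@H](O)CCOCc1ccc(OC)cc1)(C(C)C)C(C)C
A6 | alternative 3 | oxepane-2-carboxylic acid with the quaternary C11 | CC(C)[Si](OCCC[C@@]1(C(=O)O)O[C@@H](CCOCc2ccc(OC)cc2)[C@](C)(O[Si](CC)(CC)CC)CC[C@@H]1O[Si](C)(C)C(C)(C)C)(C(C)C)C(C)C
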